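**Plan**

Isochromanone numbering is used: C1 lactone carbonyl, O2, C3 hemiketal carbon, C4 CH(CH3), C4a, C5 (CH3), C6 (OCH3), C7, C8 (OH), C8a.
The retrosynthesis opens the lactol (O2–C3) to its 1,5-keto acid tautomer, then cuts the ester O–CH2 bond (diazoketone plus the protected 2,4-dihydroxy-5,6-dimethylbenzoic acid) and the C3–CH2 bond (diazomethane on a C3 acid chloride).
It then cuts C8a–C1 and C4–C3 together, because in the keto acid C8a and C4 lie 1,3 across C4a and each carries one carbonyl carbon. They therefore map onto the phenol carbon and the acetyl carbon of an o-hydroxyacetophenone, whose bis-triflate should take up two molecules of CO2.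
Forward order: 2,4-dimethoxytoluene, o-hydroxyacetophenone, bis-triflate, double carboxylation, C8 demethylation and benzyl protection, release of the C3 acid, hydrogenation, diazoketone, ester coupling, hydrogenolysis; the lactol ring is the only ring formed and closes last, by itself.
Stereochemistry: C4 (S) comes from Ru–(S)-BINAP hydrogenation of the 2-arylacrylic acid, placed after all basic steps; C3 (R) is set on ring closure as the thermodynamic hemiketal (axial OH trans to the pseudo-axial C4 methyl).

Key step: step 8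

Remark: C3 is a hemiketal carbon that epimerises through the open keto acid, so only C4 has to be set by the route; the (3R) configuration is taken to be the thermodynamic one relative to (4S).

**Route**

Step 1
Reactants: 1 4,5-dimethylbenzene-1,3-diol
Product: 3 2,4-dihydroxy-5,6-dimethylbenzaldehyde, via Vilsmeier iminium chloride 2 (not isolated)
Conditions: POCl3, DMF, 0 °C to rt; then aq. NaOAc, 60 °C
Reagents that add atoms: N,N-dimethylformamide, CN(C)C=O (formyl carbon); water, O (carbonyl oxygen); phosphoryl chloride, O=P(Cl)(Cl)Cl (chloride of intermediate 2 only)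
Why: Vilsmeier–Haack formylation should occur at C6 of the resorcinol (para to one hydroxyl, ortho to the other, as in the orcinol case) and not at the more hindered carbon between the two oxygens, and hydrolysis of the iminium salt gives the aldehyde.

Step 2
Reactants: 3 2,4-dihydroxy-5,6-dimethylbenzaldehyde
Product: 4 2,4-bis(benzyloxy)-5,6-dimethylbenzaldehyde
Conditions: BnBr, K2CO3, DMF, 60 °C
Reagents that add atoms: benzyl bromide, BrCc1ccccc1
Why: Williamson ether synthesis; heating in DMF is needed to alkylate the hydrogen-bonded 2-hydroxyl as well.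

Step 3
Reactants: 4 2,4-bis(benzyloxy)-5,6-dimethylbenzaldehyde
Product: 5 2,4-bis(benzyloxy)-5,6-dimethylbenzoic acid
Conditions: NaClO2, NaH2PO4, 2-methyl-2-butene, t-BuOH/H2O, rt
Reagents that add atoms: sodium chlorite, [Na+].[O-]Cl=O
Why: Pinnick oxidation converts the hindered aryl aldehyde into the acid without touching the benzyl ethers, the alkene scavenging hypochlorous acid.

Step 4
Reactants: 6 2,4-dimethoxytoluene
Product: 7 1-(2,4-dimethoxy-5-methylphenyl)ethan-1-one
Conditions: Ac2O, Sc(OTf)3 (5 mol%), MeNO2, 50 °C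
Reagents that add atoms: acetic anhydride, CC(=O)OC(C)=O
Why: Friedel–Crafts acylation should enter the one position that is para to one methoxy group and ortho to the other without lying between the two oxygens.

Step 5
Reactants: 7 1-(2,4-dimethoxy-5-methylphenyl)ethan-1-one
Product: 8 2,4-dimethoxy-5-methylphenyl acetate
Conditions: mCPBA, CH2Cl2, rt
Reagents that add atoms: 3-chloroperoxybenzoic acid, OOC(=O)c1cccc(Cl)c1
Why: Baeyer–Villiger oxidation, in which the electron-rich aryl group migrates in preference to methyl.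

Step 6
Reactants: 8 2,4-dimethoxy-5-methylphenyl acetate
Product: 9 1-(2-hydroxy-3,5-dimethoxy-6-methylphenyl)ethan-1-one
Conditions: Sc(OTf)3 (10 mol%), toluene, 100 °C
Reagents that add atoms: none
Why: Fries rearrangement; the acetyl group should go to the only free position ortho to the phenol oxygen (para is blocked by OCH3), the carbon between that oxygen and the ring methyl.

Step 7
Reactants: 9 1-(2-hydroxy-3,5-dimethoxy-6-methylphenyl)ethan-1-one
Product: 10 1-{3,5-dimethoxy-2-methyl-6-[(trifluoromethanesulfonyl)oxy]phenyl}ethenyl trifluoromethanesulfonate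
Conditions: KHMDS (2.2 equiv), THF, −78 °C; then PhNTf2 (2.3 equiv), −78 °C to rt
Reagents that add atoms: N-phenylbis(trifluoromethanesulfonimide), O=S(=O)(N(c1ccccc1)S(=O)(=O)C(F)(F)F)C(F)(F)F
Why: O-sulfonylation of the phenoxide/enolate dianion (aryl triflate and kinetic enol triflate formation); the methyl ketone has a single enolisable side, and the triflimide is added only after the base is consumed to avoid elimination of the vinyl triflate.

Step 8
Reactants: 10 1-{3,5-dimethoxy-2-methyl-6-[(trifluoromethanesulfonyl)oxy]phenyl}ethenyl trifluoromethanesulfonate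
Product: 11 2-(1-carboxyethenyl)-4,6-dimethoxy-3-methylbenzoic acid
Conditions: CoI2(2,9-dimethyl-1,10-phenanthroline) (10 mol%), Mn powder (4 equiv), CO2 (1 atm), DMA, 25 to 60 °C; then 1 M HCl
Reagents that add atoms: carbon dioxide, O=C=O
Why: Mn reduces the Co(II) precatalyst to low-valent cobalt, which inserts into each C(sp2)–OTf bond (the 1-arylvinyl triflate first, then the 2,6-disubstituted aryl triflate); after reduction the vinyl- and aryl-cobalt species add to CO2 and pass the carboxylates to Mn(II), so C4–C3 and C8a–C1 are formed in one flask by two turnovers on one molecule. The closest known reaction type is the Co- or Ni-catalysed reductive carboxylation of alkenyl triflates and of sterically hindered aryl triflates with CO2 and Mn. No ring is closed and no stereocentre is formed: C4 stays sp2 (C4=CH2) so that its configuration can be set by hydrogenation in step 12, and the lactol ring closes only in step 15. The step needs CO2 capture to win over hydro-detriflation and reductive homocoupling at both sites; the two ortho substituents at C8a (OCH3 and the vinyl unit) disfavour homocoupling, dry CO2-saturated DMA limits protonation, and the first-formed acrylate cannot add to the aryl–metal bond (only 4-exo or 5-endo modes are available).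

Step 9
Reactants: 11 2-(1-carboxyethenyl)-4,6-dimethoxy-3-methylbenzoic acid
Product: 12 2-(1-carboxyethenyl)-6-hydroxy-4-methoxy-3-methylbenzoic acid
Conditions: BCl3 (4 equiv), CH2Cl2, −78 to 0 °C; then H2O
Reagents that add atoms: none
Why: Chelation-controlled Lewis-acid ether cleavage: boron is held between the C1 carboxyl and the adjacent C8 methoxy oxygen and chloride removes that methyl only, while the C6 methoxy group, which has no neighbouring carbonyl, should survive at or below 0 °C.

Step 10
Reactants: 12 2-(1-carboxyethenyl)-6-hydroxy-4-methoxy-3-methylbenzoic acid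
Product: 13 benzyl 6-(benzyloxy)-2-[3-(benzyloxy)-3-oxoprop-1-en-2-yl]-4-methoxy-3-methylbenzoate
Conditions: BnBr (3.6 equiv), K2CO3, DMF, rt to 40 °C
Reagents that add atoms: benzyl bromide, BrCc1ccccc1
Why: SN2 alkylation of the phenoxide and of both carboxylates (Williamson type), which protects C8–OH and the C1 acid for the rest of the route.

Step 11
Reactants: 13 benzyl 6-(benzyloxy)-2-[3-(benzyloxy)-3-oxoprop-1-en-2-yl]-4-methoxy-3-methylbenzoate
Product: 14 2-{3-(benzyloxy)-2-[(benzyloxy)carbonyl]-5-methoxy-6-methylphenyl}prop-2-enoic acid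
Conditions: LiOH·H2O (1.5 equiv), THF/H2O, 0 °C to rt; then 1 M HCl
Reagents that add atoms: lithium hydroxide, [Li+].[OH-]
Why: Saponification (BAc2) discriminated by steric hindrance: hydroxide reaches the acrylate ester but not the benzoate ester, which is flanked by two ortho substituents.

Step 12
Reactants: 14 2-{3-(benzyloxy)-2-[(benzyloxy)carbonyl]-5-methoxy-6-methylphenyl}prop-2-enoic acid
Product: 15 (2S)-2-{3-(benzyloxy)-2-[(benzyloxy)carbonyl]-5-methoxy-6-methylphenyl}propanoic acid
Conditions: Ru(OAc)2[(S)-BINAP] (1 mol%), H2 (100 atm), MeOH, rt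
Reagents that add atoms: none
Why: Ru(II)–BINAP asymmetric hydrogenation of a 2-arylacrylic acid (the naproxen reaction): the carboxylate binds ruthenium and hydrogen is delivered to one face of C4=CH2, the (S)-ligand being expected to give the (S)-acid by analogy (the antipodal ligand is used if the sense proves opposite); the homogeneous catalyst leaves the benzyl groups intact.

Step 13
Reactants: 15 (2S)-2-{3-(benzyloxy)-2-[(benzyloxy)carbonyl]-5-methoxy-6-methylphenyl}propanoic acid
Product: 17 benzyl 6-(benzyloxy)-2-[(2S)-4-diazo-3-oxobutan-2-yl]-4-methoxy-3-methylbenzoate, via acid chloride 16 (not isolated)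
Conditions: (COCl)2, DMF (cat.), CH2Cl2, 0 °C; concentrate; then CH2N2 (3 equiv), Et2O, 0 °C
Reagents that add atoms: diazomethane, C=[N+]=[N-]; oxalyl chloride, O=C(Cl)C(=O)Cl (chlorine of intermediate 16 only)
Why: Acid chloride formation followed by acylation of diazomethane (first stage of the Arndt–Eistert sequence, the second equivalent of CH2N2 removing HCl); no amine base is present, so ketene formation and loss of the C4 configuration should be avoided.

Step 14
Reactants: 17 benzyl 6-(benzyloxy)-2-[(2S)-4-diazo-3-oxobutan-2-yl]-4-methoxy-3-methylbenzoate; 5 2,4-bis(benzyloxy)-5,6-dimethylbenzoic acid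
Product: 18 benzyl 6-(benzyloxy)-2-[(2S)-4-{[2,4-bis(benzyloxy)-5,6-dimethylbenzoyl]oxy}-3-oxobutan-2-yl]-4-methoxy-3-methylbenzoate
Conditions: Rh2(OAc)4 (1 mol%), CH2Cl2, rt, slow addition of 17 to 5 (1.5 equiv)
Reagents that add atoms: none
Why: Rh(II)-carbenoid O–H insertion into a carboxylic acid gives the acyloxymethyl ketone under neutral conditions, joining the two halves without touching C4.

Step 15
Reactants: 18 benzyl 6-(benzyloxy)-2-[(2S)-4-{[2,4-bis(benzyloxy)-5,6-dimethylbenzoyl]oxy}-3-oxobutan-2-yl]-4-methoxy-3-methylbenzoate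
Product: 20 [(3R,4S)-3,8-dihydroxy-6-methoxy-4,5-dimethyl-1-oxo-3,4-dihydro-1H-isochromen-3-yl]methyl 2,4-dihydroxy-5,6-dimethylbenzoate, via open-chain keto acid 19 (not isolated)
Conditions: H2 (1 atm), 10% Pd/C, EtOAc, rt
Reagents that add atoms: none
Why: Hydrogenolysis of the three benzyl ethers and the benzyl ester; the freed C1 acid adds to the C3 ketone (6-exo-trig) to close the lactol, C4 is untouched under neutral conditions, and C3 should settle as the (R)-hemiketal by thermodynamic control through ring–chain tautomerism.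

**Compound list**

1 | 4,5-dimethylbenzene-1,3-diol | Oc1cc(O)c(C)c(C)c1 | starting material
2 | (2,4-dihydroxy-5,6-dimethylbenzylidene)dimethyliminium chloride | C[N+](C)=Cc1c(O)cc(O)c(C)c1C.[Cl-] | intermediate (not isolated)
3 | 2,4-dihydroxy-5,6-dimethylbenzaldehyde | O=Cc1c(O)cc(O)c(C)c1C | intermediate
4 | 2,4-bis(benzyloxy)-5,6-dimethylbenzaldehyde | O=Cc1c(OCc2ccccc2)cc(OCc2ccccc2)c(C)c1C | intermediate
5 | 2,4-bis(benzyloxy)-5,6-dimethylbenzoic acid | OC(=O)c1c(OCc2ccccc2)cc(OCc2ccccc2)c(C)c1C | intermediate
6 | 2,4-dimethoxytoluene | COc1cc(OC)ccc1C | starting material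
7 | 1-(2,4-dimethoxy-5-methylphenyl)ethan-1-one | COc1cc(OC)c(C(C)=O)cc1C | intermediate
8 | 2,4-dimethoxy-5-methylphenyl acetate | COc1cc(OC)c(OC(C)=O)cc1C | intermediate
9 | 1-(2-hydroxy-3,5-dimethoxy-6-methylphenyl)ethan-1-one | COc1cc(OC)c(O)c(C(C)=O)c1C | intermediate
10 | 1-{3,5-dimethoxy-2-methyl-6-[(trifluoromethanesulfonyl)oxy]phenyl}ethenyl trifluoromethanesulfonate | COc1cc(OC)c(OS(=O)(=O)C(F)(F)F)c(C(=C)OS(=O)(=O)C(F)(F)F)c1C | intermediate
11 | 2-(1-carboxyethenyl)-4,6-dimethoxy-3-methylbenzoic acid | COc1cc(OC)c(C(=O)O)c(C(=C)C(=O)O)c1C | intermediate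
12 | 2-(1-carboxyethenyl)-6-hydroxy-4-methoxy-3-methylbenzoic acid | COc1cc(O)c(C(=O)O)c(C(=C)C(=O)O)c1C | intermediate
13 | benzyl 6-(benzyloxy)-2-[3-(benzyloxy)-3-oxoprop-1-en-2-yl]-4-methoxy-3-methylbenzoate | COc1cc(OCc2ccccc2)c(C(=O)OCc2ccccc2)c(C(=C)C(=O)OCc2ccccc2)c1C | intermediate
14 | 2-{3-(benzyloxy)-2-[(benzyloxy)carbonyl]-5-methoxy-6-methylphenyl}prop-2-enoic acid | COc1cc(OCc2ccccc2)c(C(=O)OCc2ccccc2)c(C(=C)C(=O)O)c1C | intermediate
15 | (2S)-2-{3-(benzyloxy)-2-[(benzyloxy)carbonyl]-5-methoxy-6-methylphenyl}propanoic acid | COc1cc(OCc2ccccc2)c(C(=O)OCc2ccccc2)c([C@H](C)C(=O)O)c1C | intermediate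
16 | benzyl 6-(benzyloxy)-2-[(2S)-1-chloro-1-oxopropan-2-yl]-4-methoxy-3-methylbenzoate | COc1cc(OCc2ccccc2)c(C(=O)OCc2ccccc2)c([C@H](C)C(Cl)=O)c1C | intermediate (not isolated)
17 | benzyl 6-(benzyloxy)-2-[(2S)-4-diazo-3-oxobutan-2-yl]-4-methoxy-3-methylbenzoate | COc1cc(OCc2ccccc2)c(C(=O)OCc2ccccc2)c([C@H](C)C(=O)C=[N+]=[N-])c1C | intermediate
18 | benzyl 6-(benzyloxy)-2-[(2S)-4-{[2,4-bis(benzyloxy)-5,6-dimethylbenzoyl]oxy}-3-oxobutan-2-yl]-4-methoxy-3-methylbenzoate | COc1cc(OCc2ccccc2)c(C(=O)OCc2ccccc2)c([C@H](C)C(=O)COC(=O)c2c(OCc3ccccc3)cc(OCc3ccccc3)c(C)c2C)c1C | intermediate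
19 | 2-[(2S)-4-[(2,4-dihydroxy-5,6-dimethylbenzoyl)oxy]-3-oxobutan-2-yl]-6-hydroxy-4-methoxy-3-methylbenzoic acid | COc1cc(O)c(C(=O)O)c([C@H](C)C(=O)COC(=O)c2c(O)cc(O)c(C)c2C)c1C | intermediate (not isolated)
20 | [(3R,4S)-3,8-dihydroxy-6-methoxy-4,5-dimethyl-1-oxo-3,4-dihydro-1H-isochromen-3-yl]methyl 2,4-dihydroxy-5,6-dimethylbenzoate | COc1cc(O)c2c(c1C)[C@H](C)[C@](O)(COC(=O)c1c(O)cc(O)c(C)c1C)OC2=O | target

**Step count and risks**

Total step count: 15. Longest linear sequence: 12 steps (steps 4 to 15, from 2,4-dimethoxytoluene).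

The three steps most likely to fail:

Step 8. The risk is that hydro-detriflation or S–O cleavage of the hindered aryl triflate outruns CO2 capture, so that only the vinyl position is carboxylated. The fallback sets out from bis-triflate 10. A palladium-catalysed double alkoxycarbonylation (Pd(OAc)2, Xantphos, CO 1 atm, 2-(trimethylsilyl)ethanol, Et3N, DMF, 80 °C) should give 2-(trimethylsilyl)ethyl 4,6-dimethoxy-3-methyl-2-{3-oxo-3-[2-(trimethylsilyl)ethoxy]prop-1-en-2-yl}benzoate F1, with both carbonyl carbons taken from CO instead of CO2. Fluoride (TBAF, THF) should then fragment both silylethyl esters, and the route is rejoined at diacid 11.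

Step 12. The risk is poor enantioface discrimination, or no turnover, because the twisted 2,6-disubstituted aryl group hinders the chelating binding mode of the acrylic acid. The fallback sets out from acrylic acid 14. Hydrogenation with RhCl(PPh3)3 and H2, which leaves the benzyl groups in place, should give racemic 2-{3-(benzyloxy)-2-[(benzyloxy)carbonyl]-5-methoxy-6-methylphenyl}propanoic acid F2. This is resolved by crystallisation of 1-phenylethylammonium (2S)-2-{3-(benzyloxy)-2-[(benzyloxy)carbonyl]-5-methoxy-6-methylphenyl}propanoate F3 (the amine is used as whichever enantiomer makes the salt of the (2S)-acid the less soluble one). Acidification returns to acid 15.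

Step 14. The risk is capture of the rhodium carbenoid by the neighbouring electron-rich arene (Buchner-type addition) or Wolff rearrangement competing with O–H insertion. The fallback sets out from diazoketone 17. Protonation and bromide displacement (48% aq. HBr, Et2O, −20 °C) should give benzyl 6-(benzyloxy)-2-[(2S)-4-bromo-3-oxobutan-2-yl]-4-methoxy-3-methylbenzoate F4 without a carbene intermediate. Displacement with the pre-formed caesium salt of acid 5 (DMF, 0 °C to rt, no excess base) returns to keto ester 18.

**Further compounds**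

F1 | step 8 | 2-(trimethylsilyl)ethyl 4,6-dimethoxy-3-methyl-2-{3-oxo-3-[2-(trimethylsilyl)ethoxy]prop-1-en-2-yl}benzoate | COc1cc(OC)c(C(=O)OCC[Si](C)(C)C)c(C(=C)C(=O)OCC[Si](C)(C)C)c1C
F2 | step 12 | racemic 2-{3-(benzyloxy)-2-[(benzyloxy)carbonyl]-5-methoxy-6-methylphenyl}propanoic acid | COc1cc(OCc2ccccc2)c(C(=O)OCc2ccccc2)c(C(C)C(=O)O)c1C
F3 | step 12 | 1-phenylethylammonium (2S)-2-{3-(benzyloxy)-2-[(benzyloxy)carbonyl]-5-methoxy-6-methylphenyl}propanoate (one enantiomer of the amine, drawn without its configuration) | COc1cc(OCc2ccccc2)c(C(=O)OCc2ccccc2)c([C@H](C)C(=O)[O-])c1C.CC([NH3+])c1ccccc1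
F4 | step 14 | benzyl 6-(benzyloxy)-2-[(2S)-4-bromo-3-oxobutan-2-yl]-4-methoxy-3-methylbenzoate | COc1cc(OCc2ccccc2)c(C(=O)OCc2ccccc2)c([C@H](C)C(=O)CBr)c1C
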